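**Plan**
1. Retrosynthetic cuts, in order: the C3–O ester bond (releasing linoleic acid and the C3 epimer of the alcohol), the C5–C6 sp–sp bond of the diyne, the C7–C8 bond beside the oxirane, and the C3–C4 bond of the enynol.
2. Enabling feature: C3 sits between the C1=C2 vinyl group and the C4≡C5 triple bond, so it is a secondary carbon that is both allylic and propargylic; an activated C3–O bond there can be exchanged for a carboxylate oxygen with inversion.
3. Forward order: the only ring, the C9–C10 oxirane, is made first on the decenol branch; the chain is extended from C8 to C7/C6 (triflate alkylation, then bromoalkyne), joined to the C1–C5 enynol at C5–C6, and acylated last.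
4. Stereochemistry: C9 and C10 (R,R, trans) come from D-(−)-tartrate-controlled epoxidation of an E-olefin; C3 is selected as R by a lipase and turned into S by the inverting esterification; both Z olefins arrive with linoleic acid.

Key step: step 9

Remark on the chemistry: the target carries a trans-(9R,10R)-oxirane and a (3S)-acyloxy carbon, and the lipase of step 2 is assumed to show its usual preference for the (R)-carbinol.

**Route**

Step 1
Reactants: 1 ethynyltrimethylsilane; 2 acrolein
Product: 4 rac-5-(trimethylsilyl)pent-1-en-4-yn-3-ol, via (trimethylsilyl)ethynylmagnesium bromide 3 (not isolated)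
Conditions: EtMgBr, THF, 0 °C to rt; then freshly distilled acrolein, −78 to 0 °C; aq. NH4Cl
Reagents that add atoms: none
Why: Ethylmagnesium bromide deprotonates 1 to the alkynyl Grignard reagent 3, which adds 1,2 to the carbonyl of the enal at low temperature (Grignard addition of an acetylide to an aldehyde), giving the racemic carbinol whose C3 configuration is sorted out in step 2.

Step 2
Reactants: 4 rac-5-(trimethylsilyl)pent-1-en-4-yn-3-ol
Product: 5 (R)-5-(trimethylsilyl)pent-1-en-4-yn-3-yl acetate
Conditions: Pseudomonas fluorescens lipase (Amano lipase AK), vinyl acetate, hexane, 4 Å MS, rt, stopped just short of half conversion; chromatography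
Reagents that add atoms: vinyl acetate, C=COC(C)=O
Why: Lipase-catalysed kinetic resolution by irreversible transesterification, in which Kazlauskas's rule (silylethynyl arm large, vinyl medium) predicts acetylation of the (R)-enantiomer, so the enzyme selects the C3 configuration, which a Mosher ester analysis of the methanolysed acetate should confirm.

Step 3
Reactants: 5 (R)-5-(trimethylsilyl)pent-1-en-4-yn-3-yl acetate
Product: 6 (R)-pent-1-en-4-yn-3-ol
Conditions: K2CO3 (0.2 equiv), MeOH, 0 °C to rt; extraction into Et2O, careful concentration, used as a concentrated solution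
Reagents that add atoms: none
Why: Carbonate-catalysed methanolysis cleaves the acetate by transesterification and the alkynyl C–Si bond by protodesilylation in one operation without touching the C3–O bond, so the (R) configuration is retained.

Step 4
Reactants: 7 (E)-dec-2-en-1-ol
Product: 8 [(2R,3R)-3-heptyloxiran-2-yl]methanol
Conditions: Ti(OiPr)4 (5 mol%), D-(−)-diisopropyl tartrate (6 mol%), t-BuOOH (decane), 4 Å MS, CH2Cl2, −20 °C
Reagents that add atoms: tert-butyl hydroperoxide, CC(C)(C)OO
Why: Sharpless asymmetric epoxidation of a primary E-allylic alcohol, in which the titanium–D-(−)-tartrate catalyst delivers oxygen to the olefin face that gives the (2R,3R)-epoxy alcohol and the E geometry is carried stereospecifically into the trans-oxirane, fixing C9 and C10 of the target.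

Step 5
Reactants: 8 [(2R,3R)-3-heptyloxiran-2-yl]methanol
Product: 9 [(2R,3R)-3-heptyloxiran-2-yl]methyl trifluoromethanesulfonate
Conditions: Tf2O, 2,6-lutidine, CH2Cl2, −78 °C; cold aqueous work-up, used crude at once
Reagents that add atoms: trifluoromethanesulfonic anhydride, O=S(=O)(OS(=O)(=O)C(F)(F)F)C(F)(F)F
Why: O-Sulfonylation of the primary alcohol with a hindered pyridine base at −78 °C should give the epoxy triflate without opening the oxirane or disturbing either stereocentre.

Step 6
Reactants: 9 [(2R,3R)-3-heptyloxiran-2-yl]methyl trifluoromethanesulfonate; 1 ethynyltrimethylsilane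
Product: 11 (2R,3R)-2-heptyl-3-[3-(trimethylsilyl)prop-2-yn-1-yl]oxirane, via lithium (trimethylsilyl)acetylide 10 (not isolated)
Conditions: 1, n-BuLi, THF, −78 °C; then 9 in THF, −78 to −40 °C
Reagents that add atoms: none
Why: SN2 alkylation of a lithium acetylide by a primary 2,3-epoxy triflate, where at −78 °C and without a Lewis acid the sulfonate carbon reacts far faster than the oxirane, forming the C7–C8 bond with both oxirane stereocentres retained.

Step 7
Reactants: 11 (2R,3R)-2-heptyl-3-[3-(trimethylsilyl)prop-2-yn-1-yl]oxirane
Product: 12 (2R,3R)-2-(3-bromoprop-2-yn-1-yl)-3-heptyloxirane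
Conditions: NBS (1.1 equiv), AgNO3 (0.2 equiv), acetone, rt, dark
Reagents that add atoms: N-bromosuccinimide, O=C1CCC(=O)N1Br
Why: Silver-catalysed bromodesilylation of an alkynylsilane, in which AgNO3 converts the C–Si bond into a silver acetylide that NBS brominates, and the catalytic silver loading in near-neutral acetone should spare the oxirane.

Step 8
Reactants: 6 (R)-pent-1-en-4-yn-3-ol; 12 (2R,3R)-2-(3-bromoprop-2-yn-1-yl)-3-heptyloxirane
Product: 13 (3R,9R,10R)-9,10-epoxyheptadec-1-ene-4,6-diyn-3-ol
Conditions: CuCl (10 mol%), NH2OH·HCl, 30% aq. n-BuNH2, Et2O, 0 °C; 6 in excess (1.5 equiv), 12 added slowly; argon, dark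
Reagents that add atoms: none
Why: Cadiot–Chodkiewicz coupling, in which the copper acetylide of terminal alkyne 6 couples with bromoalkyne 12 to form the C5–C6 sp–sp bond while hydroxylamine keeps copper monovalent to suppress homocoupling; the free hydroxyl, the oxirane and all three stereocentres are unaffected at 0 °C.

Step 9
Reactants: 13 (3R,9R,10R)-9,10-epoxyheptadec-1-ene-4,6-diyn-3-ol; 14 linoleic acid
Product: 16 (3S,9R,10R)-9,10-epoxyheptadec-1-ene-4,6-diyn-3-yl (9Z,12Z)-octadeca-9,12-dienoate, via alkoxytriphenylphosphonium linoleate 15 (not isolated)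
Conditions: 14 (1.3 equiv), PPh3 (1.5 equiv), DIAD (1.5 equiv, added last, dropwise), toluene, −20 to 0 °C, argon, dark
Reagents that add atoms: none
Why: PPh3 and DIAD form a phosphonium betaine that deprotonates acid 14 and transfers phosphorus to the C3 hydroxyl of 13 to give ion pair 15, whose carboxylate attacks C3 from the face opposite the departing Ph3P=O and forms the C3–O ester bond. The closest known reaction type is the Mitsunobu esterification of secondary allylic and propargylic alcohols with carboxylic acids, of which a 1-en-4-yn-3-ol is a demanding member. No ring is formed, so no mode of closure applies, and the oxirane is carried through untouched. The one new stereocentre, C3, is set as S by stereospecific inversion of the (3R) carbinol, so its control element is the configuration selected by the lipase in step 2. The step needs direct substitution at C3 to win over attack at C1 (transposition to the conjugated enediyne) and over ionisation; the inductively electron-poor C4–C7 diyne gives a C3 cation little support, and toluene at −20 °C with the azo reagent added last keeps the carboxylate in a tight ion pair next to C3. The neutral, cold medium should leave the oxirane, the C8 methylene and the skipped Z,Z-diene of the acid unchanged.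

**Compound list**
1 | ethynyltrimethylsilane | C#C[Si](C)(C)C | starting material
2 | acrolein | C=CC=O | starting material
3 | [(trimethylsilyl)ethynyl]magnesium bromide | C[Si](C)(C)C#C[Mg]Br | intermediate
4 | rac-5-(trimethylsilyl)pent-1-en-4-yn-3-ol | C=CC(O)C#C[Si](C)(C)C | intermediate
5 | (R)-5-(trimethylsilyl)pent-1-en-4-yn-3-yl acetate | C=C[C@H](C#C[Si](C)(C)C)OC(C)=O | intermediate
6 | (R)-pent-1-en-4-yn-3-ol | C=C[C@H](C#C)O | intermediate
7 | (E)-dec-2-en-1-ol | OC/C=C/CCCCCCC | starting material
8 | [(2R,3R)-3-heptyloxiran-2-yl]methanol | OC[C@H]1O[C@@H]1CCCCCCC | intermediate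
9 | [(2R,3R)-3-heptyloxiran-2-yl]methyl trifluoromethanesulfonate | O=S(=O)(OC[C@H]1O[C@@H]1CCCCCCC)C(F)(F)F | intermediate
10 | lithium (trimethylsilyl)acetylide | [Li+].[C-]#C[Si](C)(C)C | intermediate
11 | (2R,3R)-2-heptyl-3-[3-(trimethylsilyl)prop-2-yn-1-yl]oxirane | C[Si](C)(C)C#CC[C@H]1O[C@@H]1CCCCCCC | intermediate
12 | (2R,3R)-2-(3-bromoprop-2-yn-1-yl)-3-heptyloxirane | BrC#CC[C@H]1O[C@@H]1CCCCCCC | intermediate
13 | (3R,9R,10R)-9,10-epoxyheptadec-1-ene-4,6-diyn-3-ol | C=C[C@H](C#CC#CC[C@H]1O[C@@H]1CCCCCCC)O | intermediate
14 | linoleic acid, (9Z,12Z)-octadeca-9,12-dienoic acid | CCCCC/C=C\C/C=C\CCCCCCCC(=O)O | starting material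
15 | [(3R,9R,10R)-9,10-epoxyheptadec-1-ene-4,6-diyn-3-yl]oxy(triphenyl)phosphonium (9Z,12Z)-octadeca-9,12-dienoate | C=C[C@H](C#CC#CC[C@H]1O[C@@H]1CCCCCCC)O[P+](c1ccccc1)(c1ccccc1)c1ccccc1.CCCCC/C=C\C/C=C\CCCCCCCC(=O)[O-] | intermediate
16 | (3S,9R,10R)-9,10-epoxyheptadec-1-ene-4,6-diyn-3-yl (9Z,12Z)-octadeca-9,12-dienoate | C=C[C@@H](C#CC#CC[C@H]1O[C@@H]1CCCCCCC)OC(=O)CCCCCCC/C=C\C/C=C\CCCCC | target

**Count**
Total steps: 9. Longest linear sequence: 6 steps (7 → 8 → 9 → 11 → 12 → 13 → 16, steps 4 to 9); the enynol branch (steps 1 to 3) joins at step 8.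

**Steps most likely to fail**

Step 9. The oxyphosphonium ion pair may collapse through the allylic terminus, moving the ester to C1, or it may ionise, which would erode regiochemical and configurational integrity at C3. The fallback sets out from 4 and returns at 16; it gives up inversion and acylates with retention. The lipase run of step 2 is taken slightly beyond half conversion and the unreacted alcohol, (S)-5-(trimethylsilyl)pent-1-en-4-yn-3-ol F1, is collected. K2CO3 in methanol removes the silyl group to give (S)-pent-1-en-4-yn-3-ol F2. Cadiot–Chodkiewicz coupling of F2 with 12 under the conditions of step 8 gives (3S,9R,10R)-9,10-epoxyheptadec-1-ene-4,6-diyn-3-ol F3. Steglich esterification of F3 with 14 (DCC, catalytic DMAP, CH2Cl2, 0 °C) acylates the C3 oxygen without breaking the C3–O bond and should deliver 16.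

Step 6. The epoxy triflate may decompose before or during the alkylation, or the acetylide may attack the oxirane instead of the sulfonate carbon. The fallback sets out from 7 and returns at 11; it installs the alkyne before the epoxide oxygen. Appel bromination (CBr4, PPh3, CH2Cl2, 0 °C) converts 7 into (E)-1-bromodec-2-ene F4. Copper-mediated coupling of F4 with 1 (CuI, NaI, K2CO3, DMF, rt) gives the skipped enyne trimethyl[(E)-dodec-4-en-1-yn-1-yl]silane F5. Shi epoxidation of the isolated E-olefin of F5 (D-fructose-derived ketone catalyst, KHSO5, K2CO3, Bu4NHSO4, MeCN–dimethoxymethane, aqueous buffer, 0 °C) is expected from the spiro transition-state model to give the (R,R)-oxirane, which is 11.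

Step 7. Silver- or acid-promoted opening of the oxirane, or slow silicon-to-bromine exchange, may give mixtures. The fallback sets out from 11 and 6 and returns at 13; it exchanges the roles of the two coupling partners. K2CO3 in methanol at 0 °C desilylates 11 to (2R,3R)-2-heptyl-3-(prop-2-yn-1-yl)oxirane F6. The halogen is placed on the epoxide-free partner by treating 6 with NBS and catalytic AgNO3 in acetone to give (R)-5-bromopent-1-en-4-yn-3-ol F7. Cadiot–Chodkiewicz coupling of F6 with F7 (CuCl, NH2OH·HCl, aq. n-BuNH2, Et2O, 0 °C) forms the same C5–C6 bond and gives 13.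

**Further compounds**
F1 | step 9 | (S)-5-(trimethylsilyl)pent-1-en-4-yn-3-ol | C=C[C@@H](C#C[Si](C)(C)C)O
F2 | step 9 | (S)-pent-1-en-4-yn-3-ol | C=C[C@@H](C#C)O
F3 | step 9 | (3S,9R,10R)-9,10-epoxyheptadec-1-ene-4,6-diyn-3-ol | C=C[C@@H](C#CC#CC[C@H]1O[C@@H]1CCCCCCC)O
F4 | step 6 | (E)-1-bromodec-2-ene | BrC/C=C/CCCCCCC
F5 | step 6 | trimethyl[(E)-dodec-4-en-1-yn-1-yl]silane | C[Si](C)(C)C#CC/C=C/CCCCCCC
F6 | step 7 | (2R,3R)-2-heptyl-3-(prop-2-yn-1-yl)oxirane | C#CC[C@H]1O[C@@H]1CCCCCCC
F7 | step 7 | (R)-5-bromopent-1-en-4-yn-3-ol | C=C[C@H](C#CBr)O
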